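**Retrosynthetic overview**
1. The target is fisetinidol-(4β→6)-mollisacacidin; the last operations are desilylation and hydrogenolysis of six benzyl ethers.
2. The interflavan C4–C6' bond is made with reversed polarity by a Cu/Pd three-component syn-arylboration of the C3=C4 bond of an (S)-flav-3-ene with the lower-unit C6'-bromide, followed by C–B to C–OH oxidation. This single operation forms the bond and sets C3 and C4 of the upper unit.
3. Enabling feature: in the upper pyran ring the C3 oxygen and the C4 aryl are cis to each other and both anti to the C2 aryl, and C4 is benzylic to ring A. That is the outcome of a syn addition across the styrenic C3=C4 bond from the face opposite the C2 aryl.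
4. Both halves come from one (S)-flavanone, made by asymmetric aryl addition to 7-benzyloxychromone. Reduction and dehydration give the flav-3-ene; Rubottom oxidation, NaBH4 reduction, silylation and C6 bromination give the lower unit.
5. No ring is closed in the route: both benzopyran cores come from 7-hydroxychromone and both B rings from one arylboronic acid; only the oxidation level of the pyran rings is adjusted.

Key step: step 9

Remark: the SMILES is read as upper unit 2R,3S,4S (2,3-trans-3,4-cis) and lower unit 2R,3S,4R (2,3-trans-3,4-trans). CIP descriptors of protected intermediates change with O-substitution although no centre is inverted. Compounds 1 and 3 are taken as catalogue compounds. Primed locants refer to the lower unit.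

**Step 1**
Reactants: 1 7-hydroxy-4H-chromen-4-one
Product: 2 7-(benzyloxy)-4H-chromen-4-one
Conditions: BnBr, K2CO3, DMF, rt
Reagents that add atoms: benzyl bromide, BrCc1ccccc1
Why: Williamson O-benzylation of the only acidic phenol; the chromone ring is stable to carbonate base.

**Step 2**
Reactants: 2 7-(benzyloxy)-4H-chromen-4-one; 3 [3,4-bis(benzyloxy)phenyl]boronic acid
Product: 4 (2S)-7-(benzyloxy)-2-[3,4-bis(benzyloxy)phenyl]chroman-4-one
Conditions: [Rh(OH)(cod)]2 (cat.), MeO-F12-BIPHEP (cat., the antipode that delivers the 2S product), toluene/H2O, rt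
Reagents that add atoms: none
Why: Rh-catalysed asymmetric 1,4-addition of an arylboronic acid to a chromone (Hayashi–Miyaura type), in which the chiral bisphosphine selects the enone face and so sets C2.

**Step 3**
Reactants: 4 (2S)-7-(benzyloxy)-2-[3,4-bis(benzyloxy)phenyl]chroman-4-one
Product: 5 (2S,4S)-7-(benzyloxy)-2-[3,4-bis(benzyloxy)phenyl]chroman-4-ol
Conditions: NaBH4, THF/MeOH, 0 °C
Reagents that add atoms: none
Why: borohydride reduction of the aryl ketone, expected to give the 2,4-cis alcohol by axial hydride delivery; the C4 centre is removed in the next step.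

**Step 4**
Reactants: 5 (2S,4S)-7-(benzyloxy)-2-[3,4-bis(benzyloxy)phenyl]chroman-4-ol
Product: 6 (2S)-7-(benzyloxy)-2-[3,4-bis(benzyloxy)phenyl]-2H-chromene
Conditions: Burgess reagent, toluene, 50 °C, dark
Reagents that add atoms: none
Why: Burgess dehydration of a benzylic alcohol under neutral conditions, where only C3 carries a β-hydrogen, so the C3=C4 alkene forms without touching C2.

**Step 5**
Reactants: 4 (2S)-7-(benzyloxy)-2-[3,4-bis(benzyloxy)phenyl]chroman-4-one
Product: 9 (2R,3R)-7-(benzyloxy)-2-[3,4-bis(benzyloxy)phenyl]-3-hydroxychroman-4-one, via silyl enol ether 7 (not isolated), via silyloxy epoxide 8 (not isolated)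
Conditions: TMSOTf, Et3N, CH2Cl2, 0 °C; evaporate; DMDO, acetone, −40 → 0 °C; citric acid, MeOH, rt
Reagents that add atoms: dimethyldioxirane, CC1(C)OO1 (the C3 oxygen); trimethylsilyl triflate, C[Si](C)(C)OS(=O)(=O)C(F)(F)F (silicon carried only in 7 and 8)
Why: Rubottom oxidation by soft enolisation (no enolate, so no retro-oxa-Michael opening), in which DMDO epoxidises the enol ether anti to the C2 aryl and so sets C3 as the 2,3-trans alcohol.

**Step 6**
Reactants: 9 (2R,3R)-7-(benzyloxy)-2-[3,4-bis(benzyloxy)phenyl]-3-hydroxychroman-4-one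
Product: 10 (2R,3S,4R)-7-(benzyloxy)-2-[3,4-bis(benzyloxy)phenyl]chromane-3,4-diol
Conditions: NaBH4, THF/MeOH, 0 °C
Reagents that add atoms: none
Why: borohydride reduction of a 2,3-trans-dihydroflavonol, the classical entry to 2,3-trans-3,4-trans flavan-3,4-diols, in which axial hydride delivery places the new C4 hydroxyl equatorial and trans to the 3-OH.

**Step 7**
Reactants: 10 (2R,3S,4R)-7-(benzyloxy)-2-[3,4-bis(benzyloxy)phenyl]chromane-3,4-diol
Product: 11 (2R,3R,4R)-7-(benzyloxy)-2-[3,4-bis(benzyloxy)phenyl]-3,4-bis(tert-butyldimethylsilyloxy)chromane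
Conditions: TBSOTf, 2,6-lutidine, CH2Cl2, −40 → 0 °C
Reagents that add atoms: tert-butyldimethylsilyl triflate, CC(C)(C)[Si](C)(C)OS(=O)(=O)C(F)(F)F
Why: bis-silylation of the diol with a silyl triflate and excess hindered base, kept cold so the benzylic C4 oxygen is silylated and not ionised.

**Step 8**
Reactants: 11 (2R,3R,4R)-7-(benzyloxy)-2-[3,4-bis(benzyloxy)phenyl]-3,4-bis(tert-butyldimethylsilyloxy)chromane
Product: 12 (2R,3R,4R)-6-bromo-7-(benzyloxy)-2-[3,4-bis(benzyloxy)phenyl]-3,4-bis(tert-butyldimethylsilyloxy)chromane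
Conditions: NBS (1.0 equiv), CH2Cl2, −20 °C, dark
Reagents that add atoms: N-bromosuccinimide, O=C1CCC(=O)N1Br
Why: electrophilic aromatic bromination at C6, which is para to O1 and ortho to the 7-OBn; C8 is flanked by two oxygens and the catechol-type B ring lacks this doubly cooperative activation.

**Step 9**
Reactants: 6 (2S)-7-(benzyloxy)-2-[3,4-bis(benzyloxy)phenyl]-2H-chromene (1.5 equiv); 12 (2R,3R,4R)-6-bromo-7-(benzyloxy)-2-[3,4-bis(benzyloxy)phenyl]-3,4-bis(tert-butyldimethylsilyloxy)chromane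
Product: 14 (2R,3S,4R)-7-(benzyloxy)-4-[(2R,3R,4R)-7-(benzyloxy)-2-[3,4-bis(benzyloxy)phenyl]-3,4-bis(tert-butyldimethylsilyloxy)chroman-6-yl]-2-[3,4-bis(benzyloxy)phenyl]chroman-3-ol, via C3 pinacol boronate 13 (not isolated)
Conditions: SIMesCuCl (10 mol %), RuPhos Pd G3 (5 mol %), B2pin2 (1.5 equiv), NaOtBu (1.5 equiv), toluene, rt, dark; then 30% H2O2, 3 M NaOH, THF, 0 °C
Reagents that add atoms: hydrogen peroxide, OO (the C3 oxygen); bis(pinacolato)diboron, CC1(C)OB(OC1(C)C)B1OC(C)(C)C(C)(C)O1 (boron carried only in 13)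
Why: The NHC–Cu–Bpin species adds syn across C3=C4 of 6 on the face anti to the C2 aryl, with boron on C3 and copper on the benzylic C4; the C4–Cu bond transmetalates with retention to the aryl–Pd(RuPhos) bromide formed from 12, and reductive elimination makes the C4–C6' bond with C4 as the nucleophile and C6' as the electrophile, the reverse of the biogenetic polarity. The closest known reaction type is the Cu/Pd-cocatalysed syn-arylboration of cyclic alkenyl arenes (1,2-dihydronaphthalenes, indenes, 2H-chromenes) with aryl bromides, followed by stereoretentive C–B oxidation. No ring is closed. Both new stereocentres are controlled by the single C2 centre of 6: anti approach makes C3 2,3-trans, and syn addition makes C4 3,4-cis, the relationship that a cationic C4 arylation disfavours. The step needs regioselectivity (Cu at C4, secured by benzylic stabilisation from ring A; C6', secured by the bromine from step 8), facial selectivity (the C2 aryl) and retentive transmetalation (the RuPhos–Pd/toluene regime in which syn products are known). It also needs reductive elimination to outrun β-hydride elimination, which the bulky biarylphosphine favours.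

**Step 10**
Reactants: 14 (2R,3S,4R)-7-(benzyloxy)-4-[(2R,3R,4R)-7-(benzyloxy)-2-[3,4-bis(benzyloxy)phenyl]-3,4-bis(tert-butyldimethylsilyloxy)chroman-6-yl]-2-[3,4-bis(benzyloxy)phenyl]chroman-3-ol
Product: 15 (2R,3S,4R)-7-(benzyloxy)-4-[(2R,3S,4R)-7-(benzyloxy)-2-[3,4-bis(benzyloxy)phenyl]-3,4-dihydroxychroman-6-yl]-2-[3,4-bis(benzyloxy)phenyl]chroman-3-ol
Conditions: TBAF, AcOH, THF, 0 °C → rt
Reagents that add atoms: none
Why: fluoride cleavage of the two silyl ethers, buffered so that the benzylic C4'–O bond is neither ionised nor epimerised.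

**Step 11**
Reactants: 15 (2R,3S,4R)-7-(benzyloxy)-4-[(2R,3S,4R)-7-(benzyloxy)-2-[3,4-bis(benzyloxy)phenyl]-3,4-dihydroxychroman-6-yl]-2-[3,4-bis(benzyloxy)phenyl]chroman-3-ol
Product: 16 (2R,3S,4S)-2-(3,4-dihydroxyphenyl)-4-[(2R,3S,4R)-2-(3,4-dihydroxyphenyl)-3,4,7-trihydroxychroman-6-yl]chromane-3,7-diol
Conditions: H2 (1 atm), Pd(OH)2/C, THF/MeOH, rt
Reagents that add atoms: none
Why: neutral catalytic hydrogenolysis of the six aryl benzyl ethers, which should cleave much faster than the secondary benzylic C4'–OH or the pyran C2–O bonds.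

**Compound list**
1 | 7-hydroxy-4H-chromen-4-one | O=c1ccoc2cc(O)ccc12 | starting material
2 | 7-(benzyloxy)-4H-chromen-4-one | O=c1ccoc2cc(OCc3ccccc3)ccc12 | intermediate
3 | [3,4-bis(benzyloxy)phenyl]boronic acid | OB(O)c1ccc(OCc2ccccc2)c(OCc2ccccc2)c1 | starting material
4 | (2S)-7-(benzyloxy)-2-[3,4-bis(benzyloxy)phenyl]chroman-4-one | C(c1ccccc1)Oc1ccc2c(c1)O[C@H](c1ccc(OCc3ccccc3)c(OCc3ccccc3)c1)CC2=O | intermediate
5 | (2S,4S)-7-(benzyloxy)-2-[3,4-bis(benzyloxy)phenyl]chroman-4-ol (2,4-cis) | C(c1ccccc1)Oc1ccc2c(c1)O[C@H](c1ccc(OCc3ccccc3)c(OCc3ccccc3)c1)C[C@@H]2O | intermediate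
6 | (2S)-7-(benzyloxy)-2-[3,4-bis(benzyloxy)phenyl]-2H-chromene (flav-3-ene) | C(c1ccccc1)Oc1ccc2c(c1)O[C@H](c1ccc(OCc3ccccc3)c(OCc3ccccc3)c1)C=C2 | intermediate
7 | (2S)-7-(benzyloxy)-2-[3,4-bis(benzyloxy)phenyl]-4-(trimethylsilyloxy)-2H-chromene (silyl enol ether) | C(c1ccccc1)Oc1ccc2c(c1)O[C@H](c1ccc(OCc3ccccc3)c(OCc3ccccc3)c1)C=C2O[Si](C)(C)C | intermediate (not isolated)
8 | 3,4-epoxide of 7, oxirane oxygen anti to the C2 aryl, OTMS on C4 (silyloxy epoxide) | C(c1ccccc1)Oc1ccc2c(c1)O[C@H](c1ccc(OCc3ccccc3)c(OCc3ccccc3)c1)[C@H]3O[C@@]23O[Si](C)(C)C | intermediate (not isolated)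
9 | (2R,3R)-7-(benzyloxy)-2-[3,4-bis(benzyloxy)phenyl]-3-hydroxychroman-4-one (2,3-trans; tri-O-benzylfustin) | C(c1ccccc1)Oc1ccc2c(c1)O[C@H](c1ccc(OCc3ccccc3)c(OCc3ccccc3)c1)[C@@H](O)C2=O | intermediate
10 | (2R,3S,4R)-7-(benzyloxy)-2-[3,4-bis(benzyloxy)phenyl]chromane-3,4-diol (2,3-trans-3,4-trans) | C(c1ccccc1)Oc1ccc2c(c1)O[C@H](c1ccc(OCc3ccccc3)c(OCc3ccccc3)c1)[C@@H](O)[C@@H]2O | intermediate
11 | (2R,3R,4R)-7-(benzyloxy)-2-[3,4-bis(benzyloxy)phenyl]-3,4-bis(tert-butyldimethylsilyloxy)chromane (2,3-trans-3,4-trans) | C(c1ccccc1)Oc1ccc2c(c1)O[C@H](c1ccc(OCc3ccccc3)c(OCc3ccccc3)c1)[C@@H](O[Si](C)(C)C(C)(C)C)[C@@H]2O[Si](C)(C)C(C)(C)C | intermediate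
12 | (2R,3R,4R)-6-bromo-7-(benzyloxy)-2-[3,4-bis(benzyloxy)phenyl]-3,4-bis(tert-butyldimethylsilyloxy)chromane | Brc1cc2c(cc1OCc1ccccc1)O[C@H](c1ccc(OCc3ccccc3)c(OCc3ccccc3)c1)[C@@H](O[Si](C)(C)C(C)(C)C)[C@@H]2O[Si](C)(C)C(C)(C)C | intermediate
13 | C3 pinacol boronate of the coupled dimer (upper unit 2,3-trans-3,4-cis: Bpin on C3 and the lower-unit C6' aryl on C4, both anti to the C2 aryl) | C(c1ccccc1)Oc1ccc2c(c1)O[C@H](c1ccc(OCc3ccccc3)c(OCc3ccccc3)c1)[C@@H](B3OC(C)(C)C(C)(C)O3)[C@H]2c1cc2c(cc1OCc1ccccc1)O[C@H](c1ccc(OCc3ccccc3)c(OCc3ccccc3)c1)[C@@H](O[Si](C)(C)C(C)(C)C)[C@@H]2O[Si](C)(C)C(C)(C)C | intermediate (not isolated)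
14 | (2R,3S,4R)-7-(benzyloxy)-4-[(2R,3R,4R)-7-(benzyloxy)-2-[3,4-bis(benzyloxy)phenyl]-3,4-bis(tert-butyldimethylsilyloxy)chroman-6-yl]-2-[3,4-bis(benzyloxy)phenyl]chroman-3-ol (upper 2,3-trans-3,4-cis; lower 2,3-trans-3,4-trans) | C(c1ccccc1)Oc1ccc2c(c1)O[C@H](c1ccc(OCc3ccccc3)c(OCc3ccccc3)c1)[C@@H](O)[C@H]2c1cc2c(cc1OCc1ccccc1)O[C@H](c1ccc(OCc3ccccc3)c(OCc3ccccc3)c1)[C@@H](O[Si](C)(C)C(C)(C)C)[C@@H]2O[Si](C)(C)C(C)(C)C | intermediate
15 | (2R,3S,4R)-7-(benzyloxy)-4-[(2R,3S,4R)-7-(benzyloxy)-2-[3,4-bis(benzyloxy)phenyl]-3,4-dihydroxychroman-6-yl]-2-[3,4-bis(benzyloxy)phenyl]chroman-3-ol | C(c1ccccc1)Oc1ccc2c(c1)O[C@H](c1ccc(OCc3ccccc3)c(OCc3ccccc3)c1)[C@@H](O)[C@H]2c1cc2c(cc1OCc1ccccc1)O[C@H](c1ccc(OCc3ccccc3)c(OCc3ccccc3)c1)[C@@H](O)[C@@H]2O | intermediate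
16 | (2R,3S,4S)-2-(3,4-dihydroxyphenyl)-4-[(2R,3S,4R)-2-(3,4-dihydroxyphenyl)-3,4,7-trihydroxychroman-6-yl]chromane-3,7-diol | Oc1ccc2c(c1)O[C@H](c1ccc(O)c(O)c1)[C@@H](O)[C@H]2c1cc2c(cc1O)O[C@H](c1ccc(O)c(O)c1)[C@@H](O)[C@@H]2O | target

**Step count and risks**
Total steps: 11. Longest linear sequence: 9 (steps 1, 2, 5, 6, 7, 8, 9, 10, 11).

Step 9 (key step). What may go wrong: the syn relationship could be lost through stereoinvertive Cu-to-Pd transmetalation or epimerisation of the C4 benzylcopper. The alkoxide base could deprotonate the allylic, benzylic C2–H of 6, causing racemisation or isomerisation to the 4H-chromene. Slow reductive elimination at the crowded diarylmethine carbon could let β-hydride elimination or protodemetalation take over.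

Step 2. What may go wrong: incomplete enantiofacial control, erosion of optical purity by reversible retro-oxa-Michael opening of the flavanone under the Rh–hydroxide conditions, and protodeboronation of the electron-rich boronic acid. Fallback, setting out from 2 and 3: an achiral Pd(II)/2,2'-bipyridine-catalysed conjugate addition gives the racemic flavanone F1. Kinetic resolution by Noyori-type asymmetric transfer hydrogenation (Rh– or Ru–TsDPEN, HCO2H/Et3N, the catalyst antipode that reduces the 2R ketone) converts the unwanted enantiomer into the (2R,4R)-flavan-4-ol F2, which is separated by chromatography. The unreduced ketone is 4, where the route is rejoined.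

Step 11. What may go wrong: hydrogenolysis of the benzylic C4'–OH bond of the flavan-3,4-diol unit could compete with O-debenzylation, and acid-induced ionisation at C4' of the free phenolic product on the catalyst could cause epimerisation or self-condensation. Fallback, setting out from 15: MnO2 (CH2Cl2, rt) oxidises only the benzylic C4'–OH to give the hexa-O-benzyl 4'-ketone F3. Hydrogenolysis (H2, Pd(OH)2/C), to which the aryl ketone is inert, gives the free phenolic ketone F4. NaBH4 (EtOH, 0 °C), the classical reduction of free phenolic 2,3-trans-dihydroflavonols to 2,3-trans-3,4-trans diols, then gives 16 as the last step.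

**Further compounds**
F1 | step 2 | racemic 7-(benzyloxy)-2-[3,4-bis(benzyloxy)phenyl]chroman-4-one | C(c1ccccc1)Oc1ccc2c(c1)OC(c1ccc(OCc3ccccc3)c(OCc3ccccc3)c1)CC2=O
F2 | step 2 | (2R,4R)-7-(benzyloxy)-2-[3,4-bis(benzyloxy)phenyl]chroman-4-ol | C(c1ccccc1)Oc1ccc2c(c1)O[C@@H](c1ccc(OCc3ccccc3)c(OCc3ccccc3)c1)C[C@H]2O
F3 | step 11 | hexa-O-benzyl dimer with the lower unit as the 3'-hydroxy-4'-ketone | C(c1ccccc1)Oc1ccc2c(c1)O[C@H](c1ccc(OCc3ccccc3)c(OCc3ccccc3)c1)[C@@H](O)[C@H]2c1cc2c(cc1OCc1ccccc1)O[C@H](c1ccc(OCc3ccccc3)c(OCc3ccccc3)c1)[C@@H](O)C2=O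
F4 | step 11 | free phenolic dimer with the lower unit as the 3'-hydroxy-4'-ketone | Oc1ccc2c(c1)O[C@H](c1ccc(O)c(O)c1)[C@@H](O)[C@H]2c1cc2c(cc1O)O[C@H](c1ccc(O)c(O)c1)[C@@H](O)C2=O
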